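**Retrosynthetic overview**

- The 3,4-trans lactone is cut last at the bond from the α-carbon to its arylmethyl CH2: alkylation of the enolate of β-(3,4,5-trimethoxybenzyl)butyrolactone 10 with bromide 11.
- Lactone 10 comes from diol 8 and this from (R)-arylmethylsuccinic anhydride 7, in which both the later C=O carbon and the later O–CH2 carbon are still carbonyl carbons.
- Key disconnection: the bond from the α-carbon to the carbonyl carbon and the bond from the β-carbon to the O–CH2 carbon are made together by double carbonylation of (S)-epoxide 5 with two CO.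
- Enabling feature: the strained oxirane ring of 5 (O, the unsubstituted CH2 and the CH that carries the arylmethyl group). Its two C–O bonds are opened in turn by Co(CO)4−, the second one from the four-membered oxetanone ring of 6.
- Ring order: oxirane (step 2), then oxetanone and anhydride (step 3), then butyrolactone (step 5). Epoxide 5 comes from the Grignard reagent of 1 and (S)-epichlorohydrin 2.

Key step: step 3

Remark: the target is read as the 3,4-trans (3R,4R) lactone; 1, 2 and 11 are taken as commercially available.

**Step 1**
Reactants: 1 5-bromo-1,2,3-trimethoxybenzene; 2 (S)-2-(chloromethyl)oxirane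
Product: 4 (S)-1-chloro-3-(3,4,5-trimethoxyphenyl)propan-2-ol, via (3,4,5-trimethoxyphenyl)magnesium bromide 3 (not isolated)
Conditions: Mg, I2 (cat.), THF, reflux; then CuI (10 mol%), 2, THF, −40 → 0 °C; 1 M HCl
Reagents that add atoms: none
Why: Copper-catalysed Grignard opening of the epoxide (SN2 at the unsubstituted ring CH2 in preference to the C–Cl carbon) leaves the stereocentre of 2 untouched, so 4 should keep the S configuration.

**Step 2**
Reactants: 4 (S)-1-chloro-3-(3,4,5-trimethoxyphenyl)propan-2-ol
Product: 5 (S)-2-[(3,4,5-trimethoxyphenyl)methyl]oxirane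
Conditions: NaOH, MeOH/H2O, 0 °C → rt
Reagents that add atoms: none
Why: Intramolecular Williamson etherification (3-exo-tet) of the chlorohydrin alkoxide closes the oxirane at the former CH2Cl carbon without touching the stereocentre.

**Step 3**
Reactants: 5 (S)-2-[(3,4,5-trimethoxyphenyl)methyl]oxirane
Product: 7 (R)-3-[(3,4,5-trimethoxyphenyl)methyl]oxolane-2,5-dione, via (S)-4-[(3,4,5-trimethoxyphenyl)methyl]oxetan-2-one 6 (not isolated)
Conditions: [(ClTPP)Al(THF)2][Co(CO)4] (2 mol%; ClTPP = meso-tetrakis(4-chlorophenyl)porphyrinato), CO (60 bar), 1,4-dioxane, 90 °C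
Reagents that add atoms: carbon monoxide, [C-]#[O+] (two molecules)
Why: Ring-expanding double carbonylation by a Lewis acid/cobaltate ion pair, the closest known reaction being the one-pot epoxide → β-lactone → succinic anhydride carbonylation with this catalyst class. Mechanism: the aluminium cation binds the oxirane oxygen, Co(CO)4− opens the ring by SN2 at the unsubstituted CH2, CO inserts into the Co–C bond and the aluminium alkoxide attacks the acylcobalt carbon to close oxetanone 6 (4-exo-trig); the ion pair then opens 6 by SN2 at its O-bearing CH carbon, a second CO inserts and the aluminium carboxylate closes the anhydride (5-exo-trig). The two new C–C bonds (CH2–C=O and CH–C=O) therefore both come from CO, and release of the oxirane strain and then of the oxetanone strain drives each opening. No new stereocentre is made; the existing one is untouched in the first carbonylation and inverted in the second (backside attack of the cobaltate, then CO insertion with retention), so S-configured 5 should give R-configured 7 stereospecifically. The step needs attack at CH2 first (secured by the monosubstituted oxirane, primary against secondary carbon), alkyl–O and not acyl–O cleavage of 6 (secured by the soft cobaltate and the ring strain), and carbonylation faster than Lewis-acid isomerisation of 5 to a ketone (secured by high CO pressure and by dioxane, which supports both stages).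

**Step 4**
Reactants: 7 (R)-3-[(3,4,5-trimethoxyphenyl)methyl]oxolane-2,5-dione
Product: 8 (R)-2-[(3,4,5-trimethoxyphenyl)methyl]butane-1,4-diol
Conditions: LiAlH4, THF, 0 °C → rt (inverse addition); then H2O
Reagents that add atoms: none
Why: Exhaustive hydride reduction of the cyclic anhydride gives the 1,4-diol, and the stereocentre should survive because reduction of the adjacent carbonyl is much faster than its enolisation at low temperature.

**Step 5**
Reactants: 8 (R)-2-[(3,4,5-trimethoxyphenyl)methyl]butane-1,4-diol
Product: 10 (R)-4-[(3,4,5-trimethoxyphenyl)methyl]oxolan-2-one, via (4R)-4-[(3,4,5-trimethoxyphenyl)methyl]oxolan-2-ol 9 (not isolated)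
Conditions: Cu(MeCN)4OTf (5 mol%), 2,2'-bipyridine (5 mol%), TEMPO (5 mol%), N-methylimidazole (10 mol%), air, MeCN, rt
Reagents that add atoms: none
Why: Copper/nitroxyl aerobic oxidative lactonisation of an unsymmetrical diol is strongly biased by sterics, so the unbranched CH2CH2OH arm should be oxidised to the aldehyde, which closes to lactol 9 and is oxidised on to the lactone, leaving the β-branched CH2OH as the ring O–CH2.

**Step 6**
Reactants: 10 (R)-4-[(3,4,5-trimethoxyphenyl)methyl]oxolan-2-one; 11 4-(bromomethyl)-1,2-dimethoxybenzene
Product: 13 (3R,4R)-3-[(3,4-dimethoxyphenyl)methyl]-4-[(3,4,5-trimethoxyphenyl)methyl]oxolan-2-one (the target), via lithium (4R)-4-[(3,4,5-trimethoxyphenyl)methyl]-4,5-dihydrofuran-2-olate 12 (not isolated)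
Conditions: LiN(SiMe3)2, THF, −78 °C; then 11, DMPU, −78 → −30 °C; aq NH4Cl
Reagents that add atoms: none
Why: Enolate alkylation of a β-substituted γ-butyrolactone, in which the benzyl bromide approaches the planar lithium enolate anti to the β-arylmethyl group, should set the new α-stereocentre trans (3R) under substrate control.

**Compound list**

1 | 5-bromo-1,2,3-trimethoxybenzene | COc1cc(Br)cc(OC)c1OC | starting material
2 | (S)-2-(chloromethyl)oxirane, (S)-epichlorohydrin | ClC[C@@H]1CO1 | starting material
3 | (3,4,5-trimethoxyphenyl)magnesium bromide | COc1cc([Mg]Br)cc(OC)c1OC | intermediate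
4 | (S)-1-chloro-3-(3,4,5-trimethoxyphenyl)propan-2-ol | COc1cc(C[C@H](O)CCl)cc(OC)c1OC | intermediate
5 | (S)-2-[(3,4,5-trimethoxyphenyl)methyl]oxirane | COc1cc(C[C@H]2CO2)cc(OC)c1OC | intermediate
6 | (S)-4-[(3,4,5-trimethoxyphenyl)methyl]oxetan-2-one | COc1cc(C[C@H]2CC(=O)O2)cc(OC)c1OC | intermediate
7 | (R)-3-[(3,4,5-trimethoxyphenyl)methyl]oxolane-2,5-dione | COc1cc(C[C@@H]2CC(=O)OC2=O)cc(OC)c1OC | intermediate
8 | (R)-2-[(3,4,5-trimethoxyphenyl)methyl]butane-1,4-diol | COc1cc(C[C@@H](CO)CCO)cc(OC)c1OC | intermediate
9 | (4R)-4-[(3,4,5-trimethoxyphenyl)methyl]oxolan-2-ol, both anomers | COc1cc(C[C@H]2COC(O)C2)cc(OC)c1OC | intermediate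
10 | (R)-4-[(3,4,5-trimethoxyphenyl)methyl]oxolan-2-one | COc1cc(C[C@H]2COC(=O)C2)cc(OC)c1OC | intermediate
11 | 4-(bromomethyl)-1,2-dimethoxybenzene | COc1ccc(CBr)cc1OC | starting material
12 | lithium (4R)-4-[(3,4,5-trimethoxyphenyl)methyl]-4,5-dihydrofuran-2-olate | COc1cc(C[C@H]2COC(O[Li])=C2)cc(OC)c1OC | intermediate
13 | (3R,4R)-3-[(3,4-dimethoxyphenyl)methyl]-4-[(3,4,5-trimethoxyphenyl)methyl]oxolan-2-one | COc1ccc(C[C@H]2C(=O)OC[C@@H]2Cc2cc(OC)c(OC)c(OC)c2)cc1OC | target

**Step count and risks**

Total step count: 6. Longest linear sequence: 6 steps (1 → 13).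

Steps most likely to fail:

1. Step 3. What may go wrong: Lewis-acid isomerisation of the oxirane to a ketone competing with the first carbonylation, or stalling at the oxetanone stage so that the second C–C bond is not formed. The fallback sets out from 1 and comes back to the route at 8. A Heck reaction of 1 with dimethyl itaconate (Pd(OAc)2, P(o-tol)3, Et3N, DMF, 100 °C) should give dimethyl (E)-2-(3,4,5-trimethoxybenzylidene)succinate F1. Asymmetric hydrogenation with a cationic rhodium bisphospholane catalyst such as [Rh(cod)(Et-DuPHOS)]BF4 (ligand enantiomer chosen for the R product, H2, MeOH) should give dimethyl (R)-2-[(3,4,5-trimethoxyphenyl)methyl]succinate F2. LiAlH4 reduction of both esters then gives diol 8.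

2. Step 5. What may go wrong: poor site selectivity between the two primary alcohols, with oxidation starting at the β-branched CH2OH and leading to the regioisomeric α-substituted lactone. The fallback sets out from 7 and comes back at 10. NaBH4 in THF at 0 °C, then aqueous HCl, is used: small hydrides are known to attack unsymmetrical succinic anhydrides preferentially at the carbonyl next to the substituted carbon, which is the carbonyl that has to become the ring O–CH2. The hydroxy acid closes to 10 on acidification, and the minor regioisomeric lactone would be removed by chromatography (no new compound on this path, F0).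

3. Step 6. What may go wrong: over-alkylation through proton exchange between product and enolate, or incomplete trans selectivity. The fallback sets out from 10 and comes back at 13. Aldol addition of the lithium enolate of 10 to 3,4-dimethoxybenzaldehyde (LiN(SiMe3)2, THF, −78 °C) should give the 3,4-trans adduct (3S,4R)-3-[(3,4-dimethoxyphenyl)(hydroxy)methyl]-4-[(3,4,5-trimethoxyphenyl)methyl]oxolan-2-one F3 as a mixture of carbinol epimers; the aldolate cannot add a second time. Hydrogenolysis of the benzylic C–O bond (H2, Pd/C, AcOH, cat. HClO4) should converge both epimers on 13.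

**Further compounds**

F1 | step 3 | dimethyl (E)-2-(3,4,5-trimethoxybenzylidene)succinate | COC(=O)C/C(=C\c1cc(OC)c(OC)c(OC)c1)C(=O)OC
F2 | step 3 | dimethyl (R)-2-[(3,4,5-trimethoxyphenyl)methyl]succinate | COC(=O)C[C@@H](Cc1cc(OC)c(OC)c(OC)c1)C(=O)OC
F0 | step 5 | none | none
F3 | step 6 | (3S,4R)-3-[(3,4-dimethoxyphenyl)(hydroxy)methyl]-4-[(3,4,5-trimethoxyphenyl)methyl]oxolan-2-one, both carbinol epimers | COc1ccc(C(O)[C@H]2C(=O)OC[C@@H]2Cc2cc(OC)c(OC)c(OC)c2)cc1OC
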